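**Strategy.** Each chroman is disconnected at C3, the ring C carbon that bears ring B and sits between C2 (OCH2) and C4 (ArCH2). Removing this single carbon leaves the C2=C3 bond of a benzofuran. The key step therefore lets a twofold-symmetric bis(arylchlorocarbene), released from the bis(3-chlorodiazirine) of the 4',4'-linked diaryl ether core (2'-OMe, 3'-OBn), insert one carbon into each of two 6-benzyloxybenzofurans. In one operation both ring C units appear as benzopyrylium rings and all four C2–C3 and C3–C4 bonds are made. Hydride reduction, a double iridium-catalysed asymmetric hydrogenation that sets both 3R centres, and a single hydrogenolysis complete the route.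

Key step: step 8

Assumption: the SMILES is read as R at both C3 centres (priorities C2 > C1' > C4 > H), in isoflavan numbering (ring A benzo, ring C pyran, ring B pendant aryl). All four phenols are carried as benzyl ethers so that one hydrogenolysis frees them.

**Step 1**
Reactants: 1 4-fluoro-2-methoxybenzonitrile
Product: 4 4-fluoro-3-hydroxy-2-methoxybenzonitrile, via C3 aryllithium 2 (not isolated), via lithium aryltriisopropoxyborate 3 (not isolated)
Conditions: B(OiPr)3, then LiN(iPr)2, THF, −78 °C → 0 °C; AcOH, 30% aq H2O2, 0 °C → 25 °C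
Reagents that add atoms: hydrogen peroxide, OO
Why: Directed ortho-metalation: C3–H, flanked by fluorine and methoxy, is the most acidic ring position (the site selectivity known for 3-fluoroanisoles), the borate ester already present traps the aryllithium before it can lose LiF or attack a nitrile, and peroxide oxidation of the C–B bond (1,2-shift of aryl from boron to oxygen) then gives the phenol.

**Step 2**
Reactants: 4 4-fluoro-3-hydroxy-2-methoxybenzonitrile; 5 benzyl bromide
Product: 6 3-(benzyloxy)-4-fluoro-2-methoxybenzonitrile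
Conditions: K2CO3, DMF, 40 °C
Reagents that add atoms: benzyl bromide (5), BrCc1ccccc1
Why: Williamson ether synthesis, in which the phenoxide of 4 should be alkylated by the benzylic bromide far faster at 40 °C than it can displace fluoride from a second molecule.

**Step 3**
Reactants: 6 3-(benzyloxy)-4-fluoro-2-methoxybenzonitrile (half of the batch)
Product: 8 3-(benzyloxy)-4-hydroxy-2-methoxybenzonitrile, via sulfonylethyl aryl ether 7 (not isolated)
Conditions: MeSO2CH2CH2OH, NaH, DMF, 0 °C → 25 °C; aq HCl work-up
Reagents that add atoms: 2-(methylsulfonyl)ethanol, OCCS(C)(=O)=O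
Why: Nucleophilic aromatic substitution of the fluoride para to the nitrile by the alkoxide, followed by E1cB loss of methyl vinyl sulfone, so that the reagent acts as a hydroxide equivalent that cannot hydrate the nitrile.

**Step 4**
Reactants: 6 3-(benzyloxy)-4-fluoro-2-methoxybenzonitrile; 8 3-(benzyloxy)-4-hydroxy-2-methoxybenzonitrile
Product: 9 4,4'-oxybis[3-(benzyloxy)-2-methoxybenzonitrile]
Conditions: Cs2CO3, DMSO, 100 °C
Reagents that add atoms: none
Why: Nucleophilic aromatic substitution (addition–elimination through a Meisenheimer intermediate stabilised by the para nitrile) of fluoride in 6 by the caesium phenoxide of 8, the classical diaryl ether synthesis for para-cyano fluoroarenes, in which adventitious hydrolysis of 6 would only produce more 8.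

**Step 5**
Reactants: 9 4,4'-oxybis[3-(benzyloxy)-2-methoxybenzonitrile]
Product: 11 4,4'-oxybis[3-(benzyloxy)-2-methoxybenzenecarboximidamide] dihydrochloride, via bis(lithium disilylamidinate) 10 (not isolated)
Conditions: LiN(SiMe3)2, THF, 0 °C → 40 °C; HCl, EtOH, 0 °C
Reagents that add atoms: lithium bis(trimethylsilyl)amide, [Li]N([Si](C)(C)C)[Si](C)(C)C; hydrogen chloride, Cl
Why: Addition of the silylamide to each nitrile carbon with a 1,3-silyl shift gives the N,N'-disilylamidinate, which ethanolic HCl desilylates and protonates to the amidinium chloride (the standard nitrile-to-amidine conversion for hindered, electron-rich benzonitriles).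

**Step 6**
Reactants: 11 4,4'-oxybis[3-(benzyloxy)-2-methoxybenzenecarboximidamide] dihydrochloride
Product: 12 3,3'-{oxybis[3-(benzyloxy)-2-methoxy-4,1-phenylene]}bis(3-chloro-3H-diazirine)
Conditions: aq NaOCl, LiCl, DMSO/CH2Cl2, 0 °C → 20 °C, dark; exchange into MeCN below 10 °C, never to dryness
Reagents that add atoms: sodium hypochlorite, [Na+].[O-]Cl
Why: Graham oxidation, in which hypochlorite N-chlorinates each amidine, base-induced N–N bond formation expels chloride and chloride returns at carbon to give the 3-aryl-3-chlorodiazirine; the product should be kept as a cold, dilute solution and used at once because alkoxy-substituted aryl chlorodiazirines are labile and energetic.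

**Step 7**
Reactants: 13 benzofuran-6-ol; 5 benzyl bromide
Product: 14 6-(benzyloxy)benzofuran
Conditions: K2CO3, acetone, reflux
Reagents that add atoms: benzyl bromide (5), BrCc1ccccc1
Why: Williamson ether synthesis on the phenol, the furan ring being inert to carbonate base.

**Step 8**
Reactants: 12 bis(3-chlorodiazirine) of the diaryl ether core; 14 6-(benzyloxy)benzofuran (6 equiv)
Product: 16 3,3'-{oxybis[3-(benzyloxy)-2-methoxy-4,1-phenylene]}bis[7-(benzyloxy)chromenylium] dichloride (the bis(7-benzyloxyisoflavylium) dichloride), via bis(chlorocyclopropane) adduct 15 (not isolated)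
Conditions: 14 (6 equiv, concentrated), MeCN, 45 °C, dark, slow addition of cold 12 in MeCN; Et2O, 0 °C (precipitation under argon)
Reagents that add atoms: none
Why: Proposed new method: gentle thermolysis expels N2 from each diazirine to give a singlet arylchlorocarbene, which adds by concerted [2+1] cycloaddition to the C2=C3 bond of 14 to form the fused chlorocyclopropane 15; heterolysis of C–Cl with disrotatory opening of the bond shared by the three- and five-membered rings, assisted by the ring oxygen, the aryl group on the carbinyl carbon and the para alkoxy group of ring A, then gives the aromatic benzopyrylium. The closest known reaction types are the carbon insertion of aryl chlorodiazirines into indoles and pyrroles (Ciamician–Dennstedt type) and the dihalocarbene ring expansion of benzofurans to 3-halo-2H-chromenes. Each ring C is formed by ring expansion, that is by a 2π-electron electrocyclic cyclopropyl-to-allyl cation opening of the bicycle, and not by cyclisation of an open chain. No stereocentre is created, because the carbene carbon and both furan carbons become sp2 centres of the pyrylium ring and the diastereomers of 15 converge. The step needs chemoselectivity for C2=C3 over the benzenoid rings, the ether oxygens, the ortho-methoxy C–H bonds of the carbene and unreacted diazirine; this rests on the enol ether character of that bond, on a large excess of concentrated 14 and on slow addition of 12. Regiochemistry is no issue, since the inserted carbon ends between C2 and C4 whichever way the carbene approaches.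

**Step 9**
Reactants: 16 bis(7-benzyloxyisoflavylium) dichloride
Product: 17 3,3'-{oxybis[3-(benzyloxy)-2-methoxy-4,1-phenylene]}bis[7-(benzyloxy)-2H-chromene] (the bis(isoflav-3-ene))
Conditions: NaBH4, MeCN/THF, −40 °C → 0 °C
Reagents that add atoms: none
Why: Borohydride reduction of a benzopyrylium salt, in which hydride adds to C2, the unhindered position next to the oxonium oxygen, to give the 2H-chromene whose C3=C4 bond stays conjugated to rings A and B, as established for isoflavylium salts.

**Step 10**
Reactants: 17 bis(isoflav-3-ene)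
Product: 18 (3R,3'R)-3,3'-{oxybis[3-(benzyloxy)-2-methoxy-4,1-phenylene]}bis[7-(benzyloxy)-3,4-dihydro-2H-chromene]
Conditions: [Ir(cod)(ThrePHOX)][B(C6H3(CF3)2)4] (ligand antipode that gives 3R, 4 mol%), H2 (50 bar), CH2Cl2, 25 °C
Reagents that add atoms: none
Why: Iridium P,N-ligand catalysed asymmetric hydrogenation of a trisubstituted aryl alkene without a coordinating group, established for 3-aryl-2H-chromenes; each C3 centre is set under catalyst control by face-selective delivery of H2 to C3=C4, the two remote alkenes react independently so that the 3R,3'R isomer is statistically amplified over the meso form, and benzyl ethers are untouched by this catalyst.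

**Step 11**
Reactants: 18 (3R,3'R)-tetrabenzyl ether
Product: 19 (3R,3'R)-3,3'-[oxybis(3-hydroxy-2-methoxy-4,1-phenylene)]bis(3,4-dihydro-2H-chromen-7-ol) (CNP0116832.1)
Conditions: H2 (1 atm), 10% Pd/C, THF/MeOH, 25 °C
Reagents that add atoms: none
Why: Heterogeneous hydrogenolysis of the four benzyl aryl ethers, under which the diaryl ether, the chroman C–O bonds and the C3 centres (neither acidic nor attached to a cleavable benzylic heteroatom) are unaffected.

**Compound list**
1 | 4-fluoro-2-methoxybenzonitrile | N#Cc1ccc(F)cc1OC | starting material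
2 | (3-cyano-6-fluoro-2-methoxyphenyl)lithium | [Li]c1c(F)ccc(C#N)c1OC | intermediate
3 | lithium (3-cyano-6-fluoro-2-methoxyphenyl)tri(propan-2-yloxy)borate | [Li+].CC(C)O[B-](OC(C)C)(OC(C)C)c1c(F)ccc(C#N)c1OC | intermediate
4 | 4-fluoro-3-hydroxy-2-methoxybenzonitrile | N#Cc1ccc(F)c(O)c1OC | intermediate
5 | benzyl bromide | BrCc1ccccc1 | starting material
6 | 3-(benzyloxy)-4-fluoro-2-methoxybenzonitrile | N#Cc1ccc(F)c(OCc2ccccc2)c1OC | intermediate
7 | 3-(benzyloxy)-2-methoxy-4-[2-(methylsulfonyl)ethoxy]benzonitrile | N#Cc1ccc(OCCS(C)(=O)=O)c(OCc2ccccc2)c1OC | intermediate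
8 | 3-(benzyloxy)-4-hydroxy-2-methoxybenzonitrile | N#Cc1ccc(O)c(OCc2ccccc2)c1OC | intermediate
9 | 4,4'-oxybis[3-(benzyloxy)-2-methoxybenzonitrile] | N#Cc1ccc(Oc2ccc(C#N)c(OC)c2OCc3ccccc3)c(OCc3ccccc3)c1OC | intermediate
10 | dilithium bis[N,N'-bis(trimethylsilyl)amidinate] derived from 9 | C[Si](C)(C)N=C(N([Li])[Si](C)(C)C)c1ccc(Oc2ccc(C(=N[Si](C)(C)C)N([Li])[Si](C)(C)C)c(OC)c2OCc3ccccc3)c(OCc3ccccc3)c1OC | intermediate
11 | 4,4'-oxybis[3-(benzyloxy)-2-methoxybenzenecarboximidamide] dihydrochloride | NC(=N)c1ccc(Oc2ccc(C(N)=N)c(OC)c2OCc3ccccc3)c(OCc3ccccc3)c1OC.Cl.Cl | intermediate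
12 | 3,3'-{oxybis[3-(benzyloxy)-2-methoxy-4,1-phenylene]}bis(3-chloro-3H-diazirine) | ClC1(N=N1)c1ccc(Oc2ccc(C3(Cl)N=N3)c(OC)c2OCc3ccccc3)c(OCc3ccccc3)c1OC | intermediate
13 | benzofuran-6-ol | Oc1ccc2ccoc2c1 | starting material
14 | 6-(benzyloxy)benzofuran | c1cc2ccc(OCc3ccccc3)cc2o1 | intermediate
15 | 1,1'-{oxybis[3-(benzyloxy)-2-methoxy-4,1-phenylene]}bis[4-(benzyloxy)-1-chloro-1a,6b-dihydro-1H-cyclopropa[b][1]benzofuran], diastereomer mixture | ClC4(C5Oc6cc(OCc7ccccc7)ccc6C45)c1ccc(Oc2ccc(C4(Cl)C5Oc6cc(OCc7ccccc7)ccc6C45)c(OC)c2OCc3ccccc3)c(OCc3ccccc3)c1OC | intermediate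
16 | 3,3'-{oxybis[3-(benzyloxy)-2-methoxy-4,1-phenylene]}bis[7-(benzyloxy)chromenylium] dichloride | c1(-c3c[o+]c4cc(OCc5ccccc5)ccc4c3)ccc(Oc2ccc(-c3c[o+]c4cc(OCc5ccccc5)ccc4c3)c(OC)c2OCc3ccccc3)c(OCc3ccccc3)c1OC.[Cl-].[Cl-] | intermediate
17 | 3,3'-{oxybis[3-(benzyloxy)-2-methoxy-4,1-phenylene]}bis[7-(benzyloxy)-2H-chromene] | COc1c(C2=Cc3ccc(OCc4ccccc4)cc3OC2)ccc(Oc2ccc(C3=Cc4ccc(OCc5ccccc5)cc4OC3)c(OC)c2OCc2ccccc2)c1OCc1ccccc1 | intermediate
18 | (3R,3'R)-3,3'-{oxybis[3-(benzyloxy)-2-methoxy-4,1-phenylene]}bis[7-(benzyloxy)-3,4-dihydro-2H-chromene] | COc1c([C@@H]2COc3cc(OCc4ccccc4)ccc3C2)ccc(Oc2ccc([C@@H]3COc4cc(OCc5ccccc5)ccc4C3)c(OC)c2OCc2ccccc2)c1OCc1ccccc1 | intermediate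
19 | (3R,3'R)-3,3'-[oxybis(3-hydroxy-2-methoxy-4,1-phenylene)]bis(3,4-dihydro-2H-chromen-7-ol) | COc1c([C@@H]2COc3cc(O)ccc3C2)ccc(Oc2ccc([C@@H]3COc4cc(O)ccc4C3)c(OC)c2O)c1O | target

**Total step count:** 11
**Longest linear sequence:** 10 steps (steps 1–6, then 8–11); step 7 is a one-step side branch.

**Steps most likely to fail**

Step 8. The carbene may be consumed by azine formation with unreacted diazirine, by insertion into its own ortho-methoxy C–H bonds or by attack on benzenoid positions. Only one of the two arms may react, or chloride may strip benzyl groups from the alkoxypyrylium. The same fallback serves if the electron-rich bis(diazirine) does not survive its preparation in step 6. The fallback uses the classical pyrylium synthesis from a salicylaldehyde and an arylacetaldehyde equivalent; it sets out from 9 and comes back at 16. Compound 9 is reduced with iBu2AlH (toluene, −78 °C, then aqueous acid) to the dialdehyde 4,4'-oxybis[3-(benzyloxy)-2-methoxybenzaldehyde] F1. Wittig methoxymethylenation (Ph3P=CHOMe from the phosphonium chloride and KOtBu, THF, 0 °C) then gives the bis(enol ether) 1,1'-oxybis[2-(benzyloxy)-3-methoxy-4-(2-methoxyethenyl)benzene] F2 as an E/Z mixture. This masked bis(arylacetaldehyde) is condensed with two equivalents of purchased 4-(benzyloxy)-2-hydroxybenzaldehyde under dry HCl in EtOAc/AcOH at 0 °C. Aldol-type C–C bond formation, closure of the phenol onto the former enol ether carbon and loss of water and methanol should then give 16.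

Step 9. Hydride may be delivered to C4 in competition with C2, giving the 4H-chromene enol ether, and traces of water may open the pyrylium ring before reduction. The fallback sets out from 16 and comes back at 17. The salt is deliberately hydrolysed (aq NaHCO3, THF) to its pseudo-base, the bis(2H-chromen-2-ol) 3,3'-{oxybis[3-(benzyloxy)-2-methoxy-4,1-phenylene]}bis[7-(benzyloxy)-2H-chromen-2-ol] F3, which equilibrates with its ring-opened (Z)-enal. Luche reduction (NaBH4, CeCl3·7H2O, MeOH, 0 °C) of that aldehyde should give the bis(allylic alcohol) bis-phenol 2,2'-{oxybis[3-(benzyloxy)-2-methoxy-4,1-phenylene]}bis[(2Z)-3-(4-(benzyloxy)-2-hydroxyphenyl)prop-2-en-1-ol] F4. A double intramolecular Mitsunobu etherification (PPh3, DIAD, THF) then closes both pyran rings to 17, and no hydride is ever offered to C4.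

Step 10. Face selectivity may be insufficient or conversion may stall at one of the two alkenes. This would leave meso and half-reduced material that is hard to remove because the two centres are remote from each other. The fallback sets out from 17 and comes back at 19; the centre is set instead by dynamic kinetic resolution.
- Hydroboration–oxidation (BH3·THF, then NaOH/H2O2) gives the bis(trans-isoflavan-4-ol) 3,3'-{oxybis[3-(benzyloxy)-2-methoxy-4,1-phenylene]}bis[7-(benzyloxy)-3,4-dihydro-2H-chromen-4-ol] F5 as a stereoisomer mixture.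
- Dess–Martin oxidation gives the bis(isoflavanone) 3,3'-{oxybis[3-(benzyloxy)-2-methoxy-4,1-phenylene]}bis[7-(benzyloxy)-2,3-dihydro-4H-chromen-4-one] F6, whose C3 centres epimerise readily.
- Asymmetric transfer hydrogenation with dynamic kinetic resolution (RuCl(TsDPEN)(p-cymene), antipode chosen for 3R, HCO2H/Et3N) should give the bis(cis-isoflavan-4-ol) (3R,4R,3'R,4'R)-3,3'-{oxybis[3-(benzyloxy)-2-methoxy-4,1-phenylene]}bis[7-(benzyloxy)-3,4-dihydro-2H-chromen-4-ol] F7.
- H2 over Pd/C in EtOH/AcOH then removes the benzylic C4 hydroxyls together with the four benzyl ethers to give 19.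

**Further compounds**
F1 | step 8 | 4,4'-oxybis[3-(benzyloxy)-2-methoxybenzaldehyde] | O=Cc1ccc(Oc2ccc(C=O)c(OC)c2OCc3ccccc3)c(OCc3ccccc3)c1OC
F2 | step 8 | 1,1'-oxybis[2-(benzyloxy)-3-methoxy-4-(2-methoxyethenyl)benzene], E/Z mixture | COC=Cc1ccc(Oc2ccc(C=COC)c(OC)c2OCc3ccccc3)c(OCc3ccccc3)c1OC
F3 | step 9 | 3,3'-{oxybis[3-(benzyloxy)-2-methoxy-4,1-phenylene]}bis[7-(benzyloxy)-2H-chromen-2-ol] | COc1c(C2=Cc3ccc(OCc4ccccc4)cc3OC2O)ccc(Oc2ccc(C3=Cc4ccc(OCc5ccccc5)cc4OC3O)c(OC)c2OCc2ccccc2)c1OCc1ccccc1
F4 | step 9 | 2,2'-{oxybis[3-(benzyloxy)-2-methoxy-4,1-phenylene]}bis[(2Z)-3-(4-(benzyloxy)-2-hydroxyphenyl)prop-2-en-1-ol] | COc1c(/C(CO)=C/c2ccc(OCc3ccccc3)cc2O)ccc(Oc2ccc(/C(CO)=C/c3ccc(OCc4ccccc4)cc3O)c(OC)c2OCc2ccccc2)c1OCc1ccccc1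
F5 | step 10 | 3,3'-{oxybis[3-(benzyloxy)-2-methoxy-4,1-phenylene]}bis[7-(benzyloxy)-3,4-dihydro-2H-chromen-4-ol], trans, stereoisomer mixture | COc1c(C2COc3cc(OCc4ccccc4)ccc3C2O)ccc(Oc2ccc(C3COc4cc(OCc5ccccc5)ccc4C3O)c(OC)c2OCc2ccccc2)c1OCc1ccccc1
F6 | step 10 | 3,3'-{oxybis[3-(benzyloxy)-2-methoxy-4,1-phenylene]}bis[7-(benzyloxy)-2,3-dihydro-4H-chromen-4-one] | COc1c(C2COc3cc(OCc4ccccc4)ccc3C2=O)ccc(Oc2ccc(C3COc4cc(OCc5ccccc5)ccc4C3=O)c(OC)c2OCc2ccccc2)c1OCc1ccccc1
F7 | step 10 | (3R,4R,3'R,4'R)-3,3'-{oxybis[3-(benzyloxy)-2-methoxy-4,1-phenylene]}bis[7-(benzyloxy)-3,4-dihydro-2H-chromen-4-ol], cis | COc1c([C@@H]2COc3cc(OCc4ccccc4)ccc3[C@@H]2O)ccc(Oc2ccc([C@@H]3COc4cc(OCc5ccccc5)ccc4[C@@H]3O)c(OC)c2OCc2ccccc2)c1OCc1ccccc1
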